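## Structural features

The target is a 7-hydroxyisoflavone: a chromen-4-one (benzo ring A fused to pyranone ring C) joined through the single bond C3–C1′ to a benzene ring B, which is fused across C3′–C4′ to a 2,2-dimethyl-2H-pyran (ring D). Ring B is pentasubstituted: C1′ carries the chromone, C2′ a hydroxyl, C3′ the ring D carbon C4″, C4′ the ring D oxygen O1″, C5′ a methoxyl, and only C6′ keeps a hydrogen. There is no stereocentre and no stereogenic double bond, since the ring D alkene is held cis by the ring, so the problem is one of regiochemistry only. Three sites are fragile: C2 of ring C, which adds nucleophiles so that bases can open the pyranone; the styrene-like alkene C3″=C4″, which is sensitive to acid, electrophiles and hydrogenation; and the C2′-hydroxy/C5′-methoxy pair, a hydroquinone monoether that oxidises easily to a quinone. The real difficulty is to place five different substituents around ring B in the right order, above all the direction of the ring D fusion (oxygen beside the methoxyl, carbon beside the hydroxyl), and to make the hindered C3–C1′ bond. The key step uses the para relation of the C2′ hydroxyl and the C5′ methoxyl, together with the fact that C3′–C4′ can be read as the former double bond of a cyclic enol ether. A methoxy(alkenyl)carbene, one carbonyl ligand and a terminal alkyne assemble exactly this pattern, the alkyne supplying C6′–H and C1′ with the chromone already attached.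

## Logic of the disconnections

22 ⇒ 21. The O2′–C(acyl) bond and the O7–Si bond are cut, so both phenols stay masked until the last step. The reason is that a free C2′ hydroxyl para to the methoxyl would not survive the oxidation that creates the ring D alkene, and the acidic O7–H would interfere with the organometallic steps. The skeleton does not change. The forward step must remove both groups without acid (ring D alkene) and without a strongly nucleophilic base (ring C), which points to fluoride followed by mild transesterification in one pot.

21 ⇒ 20. The π bond C3″=C4″ is removed. A saturated ring D can be carried from the start as a stable cyclic enol ether, whereas a carbene bearing a 2H-pyran would not be a viable reagent. The gain is a chroman that tolerates all earlier chemistry. The forward step must take hydride from the benzylic C4″ only; the ring D oxygen ortho to the ring fusion stabilises that cation, and the acylated C2′ oxygen keeps ring B from being oxidised to a quinone.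

20 ⇒ 19. The O2′–C(acyl) bond is cut. This only sets up the oxidation above and asks for acylation of a hindered, hydrogen-bonded phenol.

19 ⇒ 10 + 17 (through 18). The bonds C5′–C6′, C1′–C2′ and C2′–C3′ are cut, and C2′ is traced back to a carbonyl ligand of 10. This one cut removes the whole of ring B and, with it, the C3–C1′ bond, which is already present in 17. It leaves two fragments of similar size, and the ring D oxygen and carbon are already attached to the future C4′ and C3′, so the direction of the ring fusion cannot go wrong. Traced atom by atom, 10 and 17 lead to exactly the substitution pattern of 19, so neither fragment needs correction. The forward step needs regioselective alkyne insertion, phenol formation in preference to five-membered ring products, tolerance of the chromone enone, and removal of chromium without oxidising the hydroquinone monoether.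

17 ⇒ 16 ⇒ 14 + 15. The C(sp)–Si bond is cut, then the C3–C(sp) bond. A terminal ethynyl group is best brought in masked, by palladium/copper coupling at a C3 iodide. The demand is an amine base that does not open ring C, and removal of silicon from carbon while the O7–Si bond stays. The latter is met by silver catalysis in a near-neutral medium.

14 ⇒ 13 ⇒ 12 ⇒ 11. The C3–I and O1–C2 bonds are cut (iodocyclisation of an enaminone), then the C2–C3 bond (one carbon added to the acetyl methyl), then the O7–Si bond. The silyl group is placed before ring C is built, so that the free para-hydroxyl of 11 never meets the methylating amide acetal. The demand is silylation of the non-chelated hydroxyl only, and survival of the aryl silyl ether through aminomethylenation and iodination.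

10 ⇒ 9 ⇒ 8 ⇒ 6 + 7. The O–CH3 bond, the bond between the carbene carbon and C6 of the dihydropyran, and the C6–Li bond are cut. This reduces the carbene complex to a simple cyclic enol ether and the metal carbonyl 7. The forward steps need deprotonation at the vinylic C–H next to oxygen and O-alkylation of the acylmetalate by a hard methylating agent.

6 ⇒ 5 ⇒ 4 ⇒ 3 ⇒ 2 ⇒ 1. The enol ether double bond is traced to loss of the anomeric oxygen from a lactol, and the lactol C–H bond to partial reduction of a lactone. The lactone ring O–C(=O) bond and one C–CH3 bond at the tertiary carbon are then cut, which leads to the keto acid 1. The demand is that the carboxylate stay inert while the methyl nucleophile adds to the ketone, and that reduction stop at the lactol.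

## Other disconnections considered

Alternative 1: The cut is the C2=C3 double bond of ring C. In the forward direction the O-formyl acylphosphorane 2-[2-(8-methoxy-5-(methoxymethoxy)-2,2-dimethyl-2H-chromen-6-yl)-2-(triphenyl-λ5-phosphanylidene)acetyl]-5-(methoxymethoxy)phenyl formate A2 would be heated. The ylide carbon of A2 (the future C3) attacks the formate carbonyl (the future C2) and phosphorus leaves as its P=O by-product. The product would be the bis(methoxymethyl)-protected isoflavone A1.
- In its favour: the closure of A2 to A1 is neutral, the regiochemistry of ring C is fixed by connectivity, no stoichiometric transition metal is used, and ring D arrives in A1 with its alkene in place.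
- Against it here: A2 presupposes a finished pentasubstituted ring B carrying a benzylic phosphorus handle, so the ordering of five substituents is only moved to an earlier stage, where it must be solved by stepwise aromatic substitution. The ketone-stabilised ylide of A2 reacts slowly with an ester carbonyl, and its aryl formate is prone to hydrolysis and acyl transfer. Freeing the two phenols of A1 needs acid in the presence of the acid-sensitive chromene.
- Comparison: on structure, A1 is already at the correct oxidation level in ring D, which is better than the chosen plan (no dehydrogenation, no temporary acetate). On mechanism, the two ring closures are equally unambiguous in regiochemistry, but only the chosen plan creates ring B. On step economy, the ring B part of A2 should cost clearly more steps than the four-step carbene complex, so the total would be longer.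

Alternative 2: The cut is the carbon–carbon double bond of ring D. In the forward direction the diene 3-ethenyl-5-methoxy-2-(methoxymethoxy)-4-[(2-methylbut-3-en-2-yl)oxy]benzaldehyde A4 would undergo ring-closing metathesis with the second-generation Grubbs catalyst. A4 loses its two terminal CH2 groups as a volatile C2 olefin and gives the chromene aldehyde 8-methoxy-5-(methoxymethoxy)-2,2-dimethyl-2H-chromene-6-carbaldehyde A3.
- In its favour: metathesis of a diene such as A4 to a 2,2-dimethyl-2H-chromene is mild, catalytic and tolerant, and it makes the alkene of A3 directly at the right oxidation level. On this point it is better than the dehydrogenation of the chosen plan.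
- Against it here: A4 needs a tertiary allyl aryl ether, which is awkward to make and apt to rearrange on heating. A4 also needs a vinyl group at the most hindered position of the ring, between two oxygens. The cut says nothing about how ring B gets its pattern, and A3 is still far from the target: its formyl carbon must become C3 by condensation with the ring A acetyl fragment and an oxidative 1,2-aryl shift, during which the ring D alkene is exposed to an electrophilic oxidant.
- Comparison: on structure, the alternative solves ring D but neither ring B nor the bond from ring B to C3. On mechanism, the metathesis of A4 is the safer single step. On step economy, the stepwise arene functionalisation before A4 and the isoflavone construction after A3 should make it longer than the chosen plan.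

Alternative 3: The cuts are the bond from the ring B fusion carbon to the benzylic carbon of ring D and the bond from the ring D oxygen to the carbon that bears the two methyl groups. In the forward direction the aryl propargyl ether 2-hydroxy-5-methoxy-4-[(2-methylbut-3-yn-2-yl)oxy]benzaldehyde A6 would be heated. A6 has only one free position ortho to the ether oxygen, the other being blocked by the methoxyl, so the [3,3] shift can go only there. Enolisation, a 1,5-hydrogen shift and an oxa six-electron ring closure should then turn A6 into 5-hydroxy-8-methoxy-2,2-dimethyl-2H-chromene-6-carbaldehyde A5.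
- In its favour: the conversion of A6 into A5 is one thermal step without reagent, the regiochemistry is unambiguous in this substitution pattern, it is the shortest access to the ring B/ring D unit, and the alkene is formed directly. On all these points it is better than the chosen plan, which needs stoichiometric chromium and a later dehydrogenation.
- Against it here: the tertiary propargyl group of A6 must be put selectively on the non-chelated hydroxyl of its precursor, and the cascade from A6 needs a high temperature. A5 still lacks rings A and C, so, as for A3, the formyl carbon must be converted into C3 by a condensation and oxidative aryl shift sequence in the presence of the electron-rich chromene and a free or protected hydroquinone monoether.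
- Comparison: on structure, the step from A6 to A5 solves rings B and D together but not the bond to the chromone. On mechanism, the pericyclic cascade is at least as predictable as the benzannulation. On step economy, the total should be about the same as the chosen plan, but less convergent. The chosen plan is preferred because one step forms ring B and delivers it already bonded to C3, from two four-step fragments. The route through A6 and A5 would be the choice if stoichiometric chromium had to be avoided.

Key step: step 9

Assumption: the target is achiral, so no stereocentre has to be set (4 and 5 are racemic and transient); in the SMILES of 18 the π-bonded Cr(CO)3 unit is written as a separate fragment.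

Step 1
Reactants: 1 4-acetylbutyric acid (5-oxohexanoic acid)
Product: 3 6,6-dimethyltetrahydro-2H-pyran-2-one, via 5-hydroxy-5-methylhexanoic acid 2 (not isolated)
Conditions: MeMgBr (2.3 equiv), THF, 0 °C → rt; then 2 M HCl, rt
Reagents that add atoms: methylmagnesium bromide, C[Mg]Br
Why: The first equivalent of the Grignard reagent turns the acid into its unreactive magnesium carboxylate and the second adds to the ketone (Grignard addition); on acidification the tertiary δ-hydroxy acid 2 should close to the six-membered lactone, helped by the gem-dimethyl effect.

Step 2
Reactants: 3 6,6-dimethyltetrahydro-2H-pyran-2-one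
Product: 4 6,6-dimethyltetrahydro-2H-pyran-2-ol (racemic lactol)
Conditions: i-Bu2AlH (1.1 equiv), CH2Cl2, −78 °C; MeOH, then aq. potassium sodium tartrate
Reagents that add atoms: none
Why: Partial reduction of a lactone by i-Bu2AlH at low temperature stops at the aluminium hemiacetal, which gives the lactol on hydrolysis; the anomeric centre forms as a racemic, equilibrating mixture and is destroyed in step 3.

Step 3
Reactants: 4 6,6-dimethyltetrahydro-2H-pyran-2-ol
Product: 6 2,2-dimethyl-3,4-dihydro-2H-pyran, via lactol mesylate 5 (not isolated)
Conditions: MsCl, Et3N, CH2Cl2, 0 → 40 °C; fractional distillation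
Reagents that add atoms: none
Why: The anomeric hydroxyl is sulfonylated, the mesylate 5 ionises to the oxocarbenium ion and Et3N removes a proton from the neighbouring ring CH2 (dehydration of a lactol to a cyclic enol ether); the only other neighbour of the anomeric carbon is the ring oxygen, so a single alkene can form.

Step 4
Reactants: 6 2,2-dimethyl-3,4-dihydro-2H-pyran; 7 chromium hexacarbonyl, Cr(CO)6
Product: 10 pentacarbonyl[(2,2-dimethyl-3,4-dihydro-2H-pyran-6-yl)(methoxy)methylidene]chromium, via lithiated dihydropyran 8 (not isolated), via lithium acylchromate 9 (not isolated)
Conditions: t-BuLi (1.1 equiv), THF, −78 → 0 °C; Cr(CO)6, Et2O, 0 °C → rt; evaporate; Me3OBF4, CH2Cl2/H2O, 0 °C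
Reagents that add atoms: trimethyloxonium tetrafluoroborate, C[O+](C)C.F[B-](F)(F)F
Why: The vinylic C6–H next to oxygen is the most acidic site and is removed by t-BuLi (α-lithiation of a cyclic enol ether); the vinyllithium adds to a carbonyl ligand of Cr(CO)6 and the acylchromate is O-methylated by the hard oxonium salt (Fischer carbene synthesis), giving the zerovalent chromium carbene complex.

Step 5
Reactants: 11 2,4-dihydroxyacetophenone
Product: 12 1-[2-hydroxy-4-(triisopropylsilyloxy)phenyl]ethanone
Conditions: TIPSCl (1.05 equiv), imidazole, CH2Cl2, 0 °C → rt
Reagents that add atoms: chlorotriisopropylsilane, CC(C)[Si](Cl)(C(C)C)C(C)C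
Why: The 2-hydroxyl is tied up in a hydrogen bond to the acetyl group and is much less nucleophilic, so silylation goes to the 4-hydroxyl; the bulky aryl triisopropylsilyl ether is chosen to last through the amine, iodine, palladium, chromium and quinone steps that follow.

Step 6
Reactants: 12 1-[2-hydroxy-4-(triisopropylsilyloxy)phenyl]ethanone
Product: 14 3-iodo-7-(triisopropylsilyloxy)chromen-4-one, via enaminone 13 (not isolated)
Conditions: Me2NCH(OMe)2, toluene, 80 °C; evaporate; I2, pyridine, CHCl3, rt
Reagents that add atoms: N,N-dimethylformamide dimethyl acetal, COC(OC)N(C)C; iodine, II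
Why: Condensation of the methyl ketone with the amide acetal gives the (E)-enaminone 13; iodine attacks its nucleophilic α-carbon, the chelated phenol adds to the iminium carbon and dimethylamine is expelled (iodocyclisation of an o-hydroxyaryl enaminone to a 3-iodochromone), with pyridine buffering the acid so that the silyl ether is kept.

Step 7
Reactants: 14 3-iodo-7-(triisopropylsilyloxy)chromen-4-one; 15 ethynyltrimethylsilane
Product: 16 7-(triisopropylsilyloxy)-3-[(trimethylsilyl)ethynyl]chromen-4-one
Conditions: PdCl2(PPh3)2 (3 mol %), CuI (5 mol %), Et3N, THF, rt
Reagents that add atoms: none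
Why: Sonogashira coupling: the C3–I bond of the chromone adds readily to the zerovalent palladium formed in situ, and the tertiary amine is not nucleophilic enough to open ring C.

Step 8
Reactants: 16 7-(triisopropylsilyloxy)-3-[(trimethylsilyl)ethynyl]chromen-4-one
Product: 17 3-ethynyl-7-(triisopropylsilyloxy)chromen-4-one
Conditions: AgNO3 (10 mol %), acetone/H2O, rt
Reagents that add atoms: none
Why: AgNO3 activates the alkynylsilane as a π-complex so that water takes the trimethylsilyl group from carbon, and the silver acetylide is protonated to turn the catalyst over (silver-catalysed protodesilylation); the near-neutral medium should leave the aryl silyl ether and the base-sensitive chromone untouched.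

Step 9
Reactants: 10 pentacarbonyl[(2,2-dimethyl-3,4-dihydro-2H-pyran-6-yl)(methoxy)methylidene]chromium; 17 3-ethynyl-7-(triisopropylsilyloxy)chromen-4-one
Product: 19 3-(5-hydroxy-8-methoxy-2,2-dimethylchroman-6-yl)-7-(triisopropylsilyloxy)chromen-4-one, via arene Cr(CO)3 complex 18 (not isolated)
Conditions: 10 (1.3 equiv), THF (0.05 M), 55 °C, Ar; then air, EtOAc, rt
Reagents that add atoms: none
Why: Thermal loss of one cis carbonyl ligand from 10 frees a site for the alkyne of 17, which inserts into the Cr=C bond with its unsubstituted carbon joined to the carbene carbon (C5′–C6′); a carbonyl ligand then inserts to give a chromium-bound dienylketene whose ketene carbon is bonded to the alkyne carbon that carries the chromone (C1′–C2′). Ring B closes by six-electron electrocyclisation of this dienylketene, the ketene carbon bonding to the dihydropyran carbon that was β to the carbene (C2′–C3′); the cyclohexadienone tautomerises to the phenol, held as the η6 Cr(CO)3 complex 18, and air oxidises the metal off. The closest known reaction type is the Dötz benzannulation of methoxy(alkenyl)carbene complexes of chromium with terminal alkynes, here with a cyclic enol ether as the alkenyl group. No stereocentre is created. The step needs regioselective insertion, and the terminal alkyne secures it: the large chromonyl group avoids the carbene end and finishes next to the carbonyl-derived C2′. It also needs phenol formation to win over cyclopentannulation and over carbene transfer to the chromone enone, which is favoured by an alkenyl carbene on chromium, an ether solvent and a temperature near 55 °C; demetalation by air and not by a strong oxidant keeps the para-methoxyphenol from going on to the quinone.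

Step 10
Reactants: 19 3-(5-hydroxy-8-methoxy-2,2-dimethylchroman-6-yl)-7-(triisopropylsilyloxy)chromen-4-one
Product: 20 8-methoxy-2,2-dimethyl-6-[4-oxo-7-(triisopropylsilyloxy)-4H-chromen-3-yl]chroman-5-yl acetate
Conditions: Ac2O, pyridine, DMAP (cat.), CH2Cl2, rt
Reagents that add atoms: acetic anhydride, CC(=O)OC(C)=O
Why: Acylation of the hindered, hydrogen-bonded phenol under nucleophilic catalysis by DMAP; the acetate lowers the electron density of the para-dioxygenated ring B and so guards it against quinone formation in step 11.

Step 11
Reactants: 20 8-methoxy-2,2-dimethyl-6-[4-oxo-7-(triisopropylsilyloxy)-4H-chromen-3-yl]chroman-5-yl acetate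
Product: 21 8-methoxy-2,2-dimethyl-6-[4-oxo-7-(triisopropylsilyloxy)-4H-chromen-3-yl]-2H-chromen-5-yl acetate
Conditions: DDQ (1.5 equiv), 1,4-dioxane, 100 °C
Reagents that add atoms: none
Why: DDQ abstracts hydride from the benzylic C4″, the cation being stabilised through ring B by the ring D oxygen ortho to the ring fusion, and loss of a C3″ proton gives the conjugated chromene (DDQ dehydrogenation of a 2,2-dimethylchroman); the quaternary C2″ prevents oxidation beyond the chromene.

Step 12
Reactants: 21 8-methoxy-2,2-dimethyl-6-[4-oxo-7-(triisopropylsilyloxy)-4H-chromen-3-yl]-2H-chromen-5-yl acetate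
Product: 22 7-hydroxy-3-(5-hydroxy-8-methoxy-2,2-dimethyl-2H-chromen-6-yl)chromen-4-one (target)
Conditions: TBAF (1.1 equiv), THF, 0 °C; then K2CO3 (cat.), MeOH, rt; aq. NH4Cl
Reagents that add atoms: none
Why: Fluoride cleaves the aryl O–Si bond and methoxide formed from K2CO3 in methanol transesterifies the aryl acetate; the 7-phenoxide formed first makes ring C electron-rich and so protects C2 against methoxide, and nothing in the sequence is acidic or oxidising, so the chromene and the hydroquinone monoether should survive.

Compound list

1 | 4-acetylbutyric acid (5-oxohexanoic acid) | CC(=O)CCCC(=O)O | starting material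
2 | 5-hydroxy-5-methylhexanoic acid | CC(C)(O)CCCC(=O)O | intermediate
3 | 6,6-dimethyltetrahydro-2H-pyran-2-one | CC1(C)CCCC(=O)O1 | intermediate
4 | 6,6-dimethyltetrahydro-2H-pyran-2-ol (racemic) | CC1(C)CCCC(O)O1 | intermediate
5 | 6,6-dimethyltetrahydro-2H-pyran-2-yl methanesulfonate (racemic) | CC1(C)CCCC(OS(C)(=O)=O)O1 | intermediate
6 | 2,2-dimethyl-3,4-dihydro-2H-pyran | CC1(C)CCC=CO1 | intermediate
7 | chromium hexacarbonyl, Cr(CO)6 | O=C=[Cr](=C=O)(=C=O)(=C=O)(=C=O)=C=O | starting material
8 | (2,2-dimethyl-3,4-dihydro-2H-pyran-6-yl)lithium | [Li]C1=CCCC(C)(C)O1 | intermediate
9 | lithium pentacarbonyl[(2,2-dimethyl-3,4-dihydro-2H-pyran-6-yl)carbonyl]chromate | [Li+].[O-]C(=[Cr](=C=O)(=C=O)(=C=O)(=C=O)=C=O)C1=CCCC(C)(C)O1 | intermediate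
10 | pentacarbonyl[(2,2-dimethyl-3,4-dihydro-2H-pyran-6-yl)(methoxy)methylidene]chromium | COC(=[Cr](=C=O)(=C=O)(=C=O)(=C=O)=C=O)C1=CCCC(C)(C)O1 | intermediate
11 | 2,4-dihydroxyacetophenone | CC(=O)c1ccc(O)cc1O | starting material
12 | 1-[2-hydroxy-4-(triisopropylsilyloxy)phenyl]ethanone | CC(=O)c1ccc(O[Si](C(C)C)(C(C)C)C(C)C)cc1O | intermediate
13 | (E)-3-(dimethylamino)-1-[2-hydroxy-4-(triisopropylsilyloxy)phenyl]prop-2-en-1-one | CN(C)/C=C/C(=O)c1ccc(O[Si](C(C)C)(C(C)C)C(C)C)cc1O | intermediate
14 | 3-iodo-7-(triisopropylsilyloxy)chromen-4-one | O=c1c(I)coc2cc(O[Si](C(C)C)(C(C)C)C(C)C)ccc12 | intermediate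
15 | ethynyltrimethylsilane | C#C[Si](C)(C)C | starting material
16 | 7-(triisopropylsilyloxy)-3-[(trimethylsilyl)ethynyl]chromen-4-one | C[Si](C)(C)C#Cc1coc2cc(O[Si](C(C)C)(C(C)C)C(C)C)ccc2c1=O | intermediate
17 | 3-ethynyl-7-(triisopropylsilyloxy)chromen-4-one | C#Cc1coc2cc(O[Si](C(C)C)(C(C)C)C(C)C)ccc2c1=O | intermediate
18 | tricarbonylchromium η6 complex of 19, the metal bound to ring B | COc1cc(-c2coc3cc(O[Si](C(C)C)(C(C)C)C(C)C)ccc3c2=O)c(O)c2c1OC(C)(C)CC2.O=C=[Cr](=C=O)=C=O | intermediate
19 | 3-(5-hydroxy-8-methoxy-2,2-dimethylchroman-6-yl)-7-(triisopropylsilyloxy)chromen-4-one | COc1cc(-c2coc3cc(O[Si](C(C)C)(C(C)C)C(C)C)ccc3c2=O)c(O)c2c1OC(C)(C)CC2 | intermediate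
20 | 8-methoxy-2,2-dimethyl-6-[4-oxo-7-(triisopropylsilyloxy)-4H-chromen-3-yl]chroman-5-yl acetate | COc1cc(-c2coc3cc(O[Si](C(C)C)(C(C)C)C(C)C)ccc3c2=O)c(OC(C)=O)c2c1OC(C)(C)CC2 | intermediate
21 | 8-methoxy-2,2-dimethyl-6-[4-oxo-7-(triisopropylsilyloxy)-4H-chromen-3-yl]-2H-chromen-5-yl acetate | COc1cc(-c2coc3cc(O[Si](C(C)C)(C(C)C)C(C)C)ccc3c2=O)c(OC(C)=O)c2c1OC(C)(C)C=C2 | intermediate
22 | 7-hydroxy-3-(5-hydroxy-8-methoxy-2,2-dimethyl-2H-chromen-6-yl)chromen-4-one | COc1cc(-c2coc3cc(O)ccc3c2=O)c(O)c2c1OC(C)(C)C=C2 | target

Total step count: 12 steps. Longest linear sequence: 8 steps (steps 5–8 followed by steps 9–12; the carbene branch, steps 1–4 followed by steps 9–12, is equally long).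

Least certain steps

Step 9 (key step). The most likely failure is slow insertion of the conjugated, chromone-bearing alkyne, so that the unsaturated carbene intermediate is used up by other paths (cyclopentannulation, uptake of two alkynes, carbene transfer to the C2=C3 enone). Oxidation of the hydroquinone monoether during demetalation is a second risk. The fallback makes ring B on a simple alkyne and joins it to the chromone by cross-coupling. It sets out from 10 and 15: the same thermal benzannulation, followed by air, should give 8-methoxy-2,2-dimethyl-6-(trimethylsilyl)chroman-5-ol F1, with silicon next to the hydroxyl. NBS in CH2Cl2 at 0 °C replaces the silyl group at its own carbon to give 6-bromo-8-methoxy-2,2-dimethylchroman-5-ol F2; any material that has already lost silicon is brominated at the same carbon, ortho to the hydroxyl. Ac2O and pyridine give 6-bromo-8-methoxy-2,2-dimethylchroman-5-yl acetate F3. Miyaura borylation (B2pin2, Pd(dppf)Cl2, KOAc, dioxane, 85 °C) gives 8-methoxy-2,2-dimethyl-6-(4,4,5,5-tetramethyl-1,3,2-dioxaborolan-2-yl)chroman-5-yl acetate F4. Suzuki–Miyaura coupling of F4 with 14 (Pd(OAc)2, SPhos, anhydrous K3PO4, toluene, 90 °C) comes back to the route at 20.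

Step 11. Hydride abstraction may be sluggish because the acetoxy group deactivates ring B, and forcing the reaction may lead to oxidative degradation of ring B. The fallback replaces hydride abstraction by radical substitution and elimination. From 20, benzylic bromination at C4 of the chroman (NBS, AIBN, PhCF3, 80 °C) should give racemic 4-bromo-8-methoxy-2,2-dimethyl-6-[4-oxo-7-(triisopropylsilyloxy)-4H-chromen-3-yl]chroman-5-yl acetate F5, and elimination of HBr with DBU in toluene returns to the route at 21.

Step 8. The O7 silyl group may be lost together with the C-silyl group, or the catalyst may stall through precipitation of the silver acetylide. The fallback gives up the selectivity. From 16, both silyl groups are removed with TBAF buffered by AcOH in THF at 0 °C to give 3-ethynyl-7-hydroxychromen-4-one F6, and TIPSCl with imidazole in CH2Cl2 re-silylates O7, returning to the route at 17.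

Step 3. The volatile, acid-sensitive enol ether may be lost on isolation, or the anomeric sulfonate may eliminate incompletely. The fallback reaches the vinyllithium without the free enol ether. From 3, enolisation and O-phosphorylation (KN(SiMe3)2, (PhO)2P(O)Cl, THF, −78 °C) should give 2,2-dimethyl-3,4-dihydro-2H-pyran-6-yl diphenyl phosphate F7. Coupling with Me3SnSnMe3 (Pd(PPh3)4, LiCl, THF, 65 °C) gives (2,2-dimethyl-3,4-dihydro-2H-pyran-6-yl)trimethylstannane F8. Tin–lithium exchange with MeLi (THF, −78 °C) comes back to the route at 8, inside step 4; steps 2 and 3 are bypassed.

## Further compounds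

F1 | step 9 | 8-methoxy-2,2-dimethyl-6-(trimethylsilyl)chroman-5-ol | COc1cc([Si](C)(C)C)c(O)c2c1OC(C)(C)CC2
F2 | step 9 | 6-bromo-8-methoxy-2,2-dimethylchroman-5-ol | COc1cc(Br)c(O)c2c1OC(C)(C)CC2
F3 | step 9 | 6-bromo-8-methoxy-2,2-dimethylchroman-5-yl acetate | COc1cc(Br)c(OC(C)=O)c2c1OC(C)(C)CC2
F4 | step 9 | 8-methoxy-2,2-dimethyl-6-(4,4,5,5-tetramethyl-1,3,2-dioxaborolan-2-yl)chroman-5-yl acetate | COc1cc(B3OC(C)(C)C(C)(C)O3)c(OC(C)=O)c2c1OC(C)(C)CC2
F5 | step 11 | 4-bromo-8-methoxy-2,2-dimethyl-6-[4-oxo-7-(triisopropylsilyloxy)-4H-chromen-3-yl]chroman-5-yl acetate (racemic) | COc1cc(-c2coc3cc(O[Si](C(C)C)(C(C)C)C(C)C)ccc3c2=O)c(OC(C)=O)c2c1OC(C)(C)CC2Br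
F6 | step 8 | 3-ethynyl-7-hydroxychromen-4-one | C#Cc1coc2cc(O)ccc2c1=O
F7 | step 3 | 2,2-dimethyl-3,4-dihydro-2H-pyran-6-yl diphenyl phosphate | CC1(C)CCC=C(OP(=O)(Oc2ccccc2)Oc2ccccc2)O1
F8 | step 3 | (2,2-dimethyl-3,4-dihydro-2H-pyran-6-yl)trimethylstannane | CC1(C)CCC=C([Sn](C)(C)C)O1
A1 | alternative 1 | 7-(methoxymethoxy)-3-[8-methoxy-5-(methoxymethoxy)-2,2-dimethyl-2H-chromen-6-yl]chromen-4-one | COCOc1ccc2c(c1)occ(-c1cc(OC)c3OC(C)(C)C=Cc3c1OCOC)c2=O
A2 | alternative 1 | 2-[2-(8-methoxy-5-(methoxymethoxy)-2,2-dimethyl-2H-chromen-6-yl)-2-(triphenyl-λ5-phosphanylidene)acetyl]-5-(methoxymethoxy)phenyl formate | O=COc1cc(OCOC)ccc1C(=O)C(=P(c1ccccc1)(c1ccccc1)c1ccccc1)c1cc(OC)c2OC(C)(C)C=Cc2c1OCOC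
A3 | alternative 2 | 8-methoxy-5-(methoxymethoxy)-2,2-dimethyl-2H-chromene-6-carbaldehyde | COCOc1c(C=O)cc(OC)c2OC(C)(C)C=Cc12
A4 | alternative 2 | 3-ethenyl-5-methoxy-2-(methoxymethoxy)-4-[(2-methylbut-3-en-2-yl)oxy]benzaldehyde | COCOc1c(C=O)cc(OC)c(OC(C)(C)C=C)c1C=C
A5 | alternative 3 | 5-hydroxy-8-methoxy-2,2-dimethyl-2H-chromene-6-carbaldehyde | COc1cc(C=O)c(O)c2c1OC(C)(C)C=C2
A6 | alternative 3 | 2-hydroxy-5-methoxy-4-[(2-methylbut-3-yn-2-yl)oxy]benzaldehyde | COc1cc(C=O)c(O)cc1OC(C)(C)C#C
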